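(All runs come from a simulation with constants of no real substance; noise was put on by code.)

The target in this flask first climbed and then, going by the south-west run, faded, so I built its peak one process at a time.

in all of them: solid substrate 0.050 M
- north-west: solid reagent 1 equiv; the very flask that is asked about, followed so far
- south-west: solid reagent 2 equiv; run made earlier
- flask: solid reagent 1.00 equiv; time 5.0 h

- north-west (time / min: target / %, solid substrate / %): 5.00: 12.3, 45.9; 12.0: 41.3, 0.1; 25.0: 49.1, 2.2; 40.0: 49.1, 0
- south-west (time / h: target / %, solid substrate / %): 0.417: 51.0, 1.3; 1.00: 49.7, 0; 2.00: 46.7, 0; 5.00: 36.1, 0

(standard deviation of a reading: 1 percentage point)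

- given per volume of solution although it is solid: solid substrate, solid reagent
- at the start none of the solid substrate is in solution
- at the start none of the solid reagent is in solution

- the moment within 5.0 h at which there is most target
- the amount of target, in percent of the solid substrate charged, at that time

First I took the main step by itself. In the north-west run, the flask asked about, the target closed on its plateau of 49.1% with this rise time:

rise time = 4.51 min

A curve that only climbs has its best at the end, 5.0 h.

Second came the side path. The runs levelled near half of the charge, at 49.1% and 51.0%, which lowered the number.

Third came the fall, seen in the south-west run at 2 equiv: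

fade time = 13.3 h

The fade time is the time in which the target shrinks by a factor of e after its climb. I borrowed it for 1.00 equiv. The peak then stands where the remaining gap over the rise time equals the plateau over the fade time:

peak time = 0.451 h

The forecast gave 0.6 h and 50%, adding “the peak may be broad and late”; its time was later than mine.

The flask gave 0.358 h and 50.0%.

    solid substrate ⇌ dissolved substrate, rate k1*(cs1 - [dissolved substrate]) while solid is left; crystals form when [dissolved substrate] > cs1 (solubility = 23.0 mM, k = 0.476 min⁻¹)
    2 dissolved substrate → side product (k = 3.59 M⁻¹ min⁻¹)
    solid reagent ⇌ partner, rate k3*(cs3 - [partner]) while solid is left; crystals form when [partner] > cs3 (solubility = 43.0 mM, k = 0.102 min⁻¹)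
    dissolved substrate + partner ⇌ target (K = 235 M⁻¹, k = 11.2 M⁻¹ min⁻¹)

From its best the target in this flask sank to 29.3% at 5.00 h, a fade time of 8.68 h, shorter than the borrowed one. At that moment the half-life of dissolved substrate, by its forward step to target alone, was 1.8 min, far shorter than that fade.

In the neighbour flask with 1.70 equiv, the south-west fade time carried its best of 51.4% from my peak time to 36.5% at 5.00 h. The computed value there was 36.6%.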